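**Retrosynthetic overview**
1. Ester C–O bond and two silyl groups: the target comes from the 4‑O‑TES germacra‑1(10),5‑diene‑4,8‑diol and O‑silylated 4‑hydroxybenzoic acid. The arene ring is bought.
2. Enabling feature: the ring is a cyclodeca‑1,6‑diene. Alkene carbons C10 and C5 face each other 1,6 across it, their partners C1 and C6 lie next to them, and C7–H/C8–O sit beside C6. A temporary C5–C10 bond turns it into a trans‑decalin (ring A = C1–C5, C10; ring B = C5–C10) in which C1–OMs and C6–B are both antiperiplanar to that bond.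
3. Ten‑membered ring: from the trans‑fused 6,8‑diene 1β‑mesylate by double hydroboration, boronate fragmentation and C8–B oxidation. This one operation sets C7, C8 and both E‑alkenes and opens the decalin.
4. Ring B: aldol condensation of a keto aldehyde made by trans‑vicinal vinylation/allylation of the ring A enone. Ring A: RCM of a diene from (R)‑linalool, which supplies C4.
5. Order of ring formation: ring A (RCM), ring B (aldol), then the ten‑membered ring (scission of C5–C10) last.

Key step: step 13

Remark: germacrane numbering is kept for all intermediates (C1H=C10(CH3), C2H2, C3H2, C4(CH3)(O), C5H=C6H, C7H(iPr), C8H(O), C9H2). In the decalins, β is the face of the C10 methyl group.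
Remark (assumption): commercial (R)‑(−)‑linalool is taken as a single enantiomer. It is the only source of chirality.

**Step 1**
Reactants: 1 (R)‑(−)‑linalool
Product: 2 (3R)‑3,7‑dimethyl‑3‑(triethylsilyloxy)octa‑1,6‑diene
Conditions: TESOTf, 2,6‑lutidine, CH2Cl2, −78 to 0 °C
Reagents that add atoms: triethylsilyl trifluoromethanesulfonate, CC[Si](CC)(CC)OS(=O)(=O)C(F)(F)F
Why: Silyl triflate silylation is the standard way to protect a hindered tertiary allylic alcohol, and the C4 stereocentre (R) bought with linalool is not touched.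

**Step 2**
Reactants: 2 linalool TES ether
Product: 3 (4R)‑4‑methyl‑4‑(triethylsilyloxy)hex‑5‑enal
Conditions: O3 (1 equiv, Sudan red indicator), CH2Cl2/MeOH, −78 °C; then Me2S, −78 °C to rt
Reagents that add atoms: ozone, [O-][O+]=O
Why: Chemoselective ozonolysis should cleave the electron‑rich trisubstituted alkene well before the hindered monosubstituted vinyl group next to the silyloxy‑bearing quaternary carbon.

**Step 3**
Reactants: 3 aldehyde; 4 isopropenylmagnesium bromide
Product: 5 (6R)‑2,6‑dimethyl‑6‑(triethylsilyloxy)octa‑1,7‑dien‑3‑ol (both C3 epimers)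
Conditions: THF, −78 to 0 °C; H2O quench
Reagents that add atoms: none
Why: Grignard 1,2‑addition brings in C10, its methyl group and a sacrificial methylene carbon that leaves as ethylene in step 4, and the new carbinol centre needs no control because step 5 oxidises it away.

**Step 4**
Reactants: 5 dienol
Product: 6 (4R)‑2,4‑dimethyl‑4‑(triethylsilyloxy)cyclohex‑2‑en‑1‑ol (both C1 epimers)
Conditions: second‑generation Grubbs catalyst (H2IMes)(PCy3)Cl2Ru=CHPh (2 mol %), CH2Cl2 (0.01 M), reflux
Reagents that add atoms: none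
Why: Ring‑closing metathesis of a mono‑ and a 1,1‑disubstituted alkene to a trisubstituted cyclohexene is reliable and closes ring A with loss of ethylene.

**Step 5**
Reactants: 6 cyclohexenol
Product: 7 (4R)‑2,4‑dimethyl‑4‑(triethylsilyloxy)cyclohex‑2‑en‑1‑one
Conditions: MnO2 (activated, excess), CH2Cl2, rt
Reagents that add atoms: none
Why: Allylic alcohol oxidation with MnO2 should convert both epimers into the single ring A enone.

**Step 6**
Reactants: 7 ring A enone; 8 vinylmagnesium bromide
Product: 9 (3R,4R)‑3‑ethenyl‑2,4‑dimethyl‑4‑(triethylsilyloxy)‑1‑(trimethylsilyloxy)cyclohex‑1‑ene (vinyl trans to OTES)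
Conditions: CuBr·SMe2 (20 mol %), TMSCl, HMPA, THF, −78 to −40 °C; Et3N, cold aq. NaHCO3 work‑up
Reagents that add atoms: chlorotrimethylsilane, C[Si](C)(C)Cl
Why: In this copper‑catalysed, TMSCl‑accelerated conjugate addition, axial attack antiperiplanar to the pseudoaxial C4–O bond should place the vinyl group (C6) on C5 trans to OTES, and the enolate is stored regiospecifically as its silyl ether.

**Step 7**
Reactants: 10 3‑bromo‑2‑(bromomethyl)prop‑1‑ene; 11 isopropylmagnesium bromide
Product: 12 2‑(bromomethyl)‑4‑methylpent‑1‑ene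
Conditions: CuI (5 mol %), Et2O/THF, −40 to 0 °C, 10 in excess
Reagents that add atoms: none
Why: Copper‑catalysed allylic substitution of one C–Br bond gives the same product by the SN2 and SN2′ paths because the dibromide is symmetric, and excess dibromide suppresses double substitution.

**Step 8**
Reactants: 9 silyl enol ether; 12 allylic bromide
Product: 14 (2R,3R,4R)‑3‑ethenyl‑2,4‑dimethyl‑2‑(4‑methyl‑2‑methylidenepentyl)‑4‑(triethylsilyloxy)cyclohexan‑1‑one, via lithium enolate 13 (not isolated)
Conditions: MeLi, THF, 0 °C; then 12, HMPA, −78 °C to rt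
Reagents that add atoms: none
Why: Si–O cleavage with MeLi releases the tetrasubstituted enolate regiospecifically, and SN2 allylation anti to the neighbouring pseudoaxial vinyl group (trans‑vicinal dialkylation) should set quaternary C10 with C9 trans to C6, which is the future trans ring fusion.

**Step 9**
Reactants: 14 dienone
Product: 15 (1R,2R,6R)‑2,6‑dimethyl‑2‑(4‑methyl‑2‑oxopentyl)‑3‑oxo‑6‑(triethylsilyloxy)cyclohexane‑1‑carbaldehyde
Conditions: O3, CH2Cl2/MeOH, −78 °C; then Me2S
Reagents that add atoms: ozone, [O-][O+]=O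
Why: Exhaustive ozonolysis unmasks in one step the C6 aldehyde from the vinyl group and the C8 ketone from the methylidene group.

**Step 10**
Reactants: 15 keto aldehyde
Product: 16 (4R,5R,10R)‑4α‑(triethylsilyloxy)‑5αH‑eudesm‑6‑ene‑1,8‑dione (trans‑decalin with both the 4β‑ and 10β‑methyl groups axial)
Conditions: pyrrolidine (20 mol %), AcOH (20 mol %), toluene, 50 °C
Reagents that add atoms: none
Why: In this amine‑catalysed intramolecular aldol condensation only attack of C7 on the C6 aldehyde gives a six‑membered ring, the aldehyde is far more electrophilic than the neopentyl C1 ketone, and the equatorial C4–O bond is poorly aligned for β‑elimination.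

**Step 11**
Reactants: 16 enedione
Product: 17 (1R,4R,5R,8R,10R)‑4α‑(triethylsilyloxy)‑5αH‑eudesm‑6‑ene‑1β,8β‑diol
Conditions: NaBH4, CeCl3·7H2O, MeOH, −20 to 0 °C
Reagents that add atoms: none
Why: Luche reduction reduces both carbonyl groups, axial hydride delivery from the α face (away from the axial C10 methyl group) should give the equatorial 1β‑alcohol needed later, and the C8 carbinol is removed in the next step.

**Step 12**
Reactants: 17 diol
Product: 19 (1R,4R,5R,10R)‑4α‑(triethylsilyloxy)‑5αH‑eudesma‑6,8‑dien‑1β‑yl methanesulfonate, via bis‑mesylate 18 (not isolated)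
Conditions: MsCl (3 equiv), Et3N, CH2Cl2, −10 °C; then DBU, rt to 40 °C
Reagents that add atoms: methanesulfonyl chloride, CS(=O)(=O)Cl
Why: After double mesylation only the allylic, pseudoaxial 8β‑mesylate has an antiperiplanar hydrogen (9α) and undergoes E2 elimination to the homoannular diene, while the equatorial neopentyl C1 mesylate has none and should stay.

**Step 13**
Reactants: 19 diene mesylate
Product: 22 (1(10)E,5E,4R,7S,8S)‑4‑(triethylsilyloxy)germacra‑1(10),5‑dien‑8‑ol, via 6,8‑bis(borane) 20 (not isolated), via C8‑boronic acid 21 (not isolated)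
Conditions: BH3·THF (6 equiv), THF, 0 °C to rt; H2O, 0 °C; 3 M aq. NaOH, 45 °C; then 30 % H2O2, 0 °C to rt
Reagents that add atoms: hydrogen peroxide, OO (oxygen on C8); borane–tetrahydrofuran, B.C1CCOC1 (boron only in 20 and 21); water, O (hydroxyl groups on boron in 21)
Why: Proposed new method: excess BH3 should add twice to the homoannular diene from the α face, opposite the axial methyl groups on C4 and C10, with boron going to C8 (away from neopentyl C9 and at the allylic position favoured in cyclic 1,3‑dienes) and to C6 (the CH end of the trisubstituted alkene), so that either order of addition and any suprafacial 1,3‑boron shift converge on 20. After water has destroyed all B–H, hydroxide makes both boron atoms tetracoordinate, but only the equatorial C6–B bond is antiperiplanar to the C5–C10 fusion bond, which is itself antiperiplanar to the equatorial C1–OMs bond, so a concerted seven‑centre Grob‑type fragmentation expels boric acid and mesylate, whereas the C8–B bond is aligned with C9–C10, which is gauche to C1–OMs, so it survives as 21 and is then oxidised by H2O2 with retention. The closest known reactions are the hydroboration/base‑induced boronate fragmentation of 10‑methyloctalinyl mesylates to (E,E)‑1‑methylcyclodeca‑1,6‑dienes (Marshall‑type fragmentation) and the dihydroboration–oxidation of cyclic 1,3‑dienes, and the only new element is that two C–B bonds of one intermediate meet different fates in one flask. The ten‑membered ring is closed by ring expansion, that is by scission of the zero‑atom bridge of the bicyclo[4.4.0]decane, not by end‑to‑end cyclisation, so no entropic or transannular penalty of medium‑ring closure is paid. C7 is set by syn H–B addition on the α face (H α, isopropyl β, 7S) and C8 by α‑face boron delivery followed by stereoretentive C–B to C–O exchange (8S), both controlled by the C10 methyl group, whose configuration was relayed from C4, and C4 itself is untouched. The E geometry of both alkenes follows from the trans fusion (C9 equatorial on ring A, C4 equatorial on ring B), and chemoselectivity requires only that peroxide be added after fragmentation is complete.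

**Step 14**
Reactants: 22 germacradienol; 23 4‑(tert‑butyldimethylsilyloxy)benzoic acid
Product: 24 (1(10)E,5E,4R,7S,8S)‑4‑(triethylsilyloxy)germacra‑1(10),5‑dien‑8‑yl 4‑(tert‑butyldimethylsilyloxy)benzoate
Conditions: DIC, DMAP, CH2Cl2, rt
Reagents that add atoms: none
Why: Steglich esterification proceeds with retention at C8 under neutral conditions that spare the acid‑sensitive diene, and the secondary C8 hydroxyl is the only free OH.

**Step 15**
Reactants: 24 bis‑silyl ester
Product: 25 (1(10)E,5E,4R,7S,8S)‑4‑hydroxygermacra‑1(10),5‑dien‑8‑yl 4‑hydroxybenzoate (target)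
Conditions: TBAF, AcOH (1:1), THF, 0 °C to rt
Reagents that add atoms: none
Why: Buffered fluoride desilylation should remove the aryl TBS and the tertiary TES ether together without acid (no transannular cyclisation) and without strong base (no ester cleavage).

**Compound list**
1 | (R)‑(−)‑linalool | CC(C)=CCC[C@@](C)(O)C=C | starting material
2 | linalool TES ether | CC(C)=CCC[C@@](C)(O[Si](CC)(CC)CC)C=C | intermediate
3 | (4R)‑4‑methyl‑4‑(triethylsilyloxy)hex‑5‑enal | O=CCC[C@@](C)(O[Si](CC)(CC)CC)C=C | intermediate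
4 | isopropenylmagnesium bromide | CC(=C)[Mg]Br | starting material
5 | (6R)‑2,6‑dimethyl‑6‑(triethylsilyloxy)octa‑1,7‑dien‑3‑ol | C=C(C)C(O)CC[C@@](C)(O[Si](CC)(CC)CC)C=C | intermediate
6 | (4R)‑2,4‑dimethyl‑4‑(triethylsilyloxy)cyclohex‑2‑en‑1‑ol | CC1=C[C@](C)(O[Si](CC)(CC)CC)CCC1O | intermediate
7 | (4R)‑2,4‑dimethyl‑4‑(triethylsilyloxy)cyclohex‑2‑en‑1‑one | CC1=C[C@](C)(O[Si](CC)(CC)CC)CCC1=O | intermediate
8 | vinylmagnesium bromide | C=C[Mg]Br | starting material
9 | TMS enol ether, vinyl trans to OTES | CC1=C(O[Si](C)(C)C)CC[C@@](C)(O[Si](CC)(CC)CC)[C@@H]1C=C | intermediate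
10 | 3‑bromo‑2‑(bromomethyl)prop‑1‑ene | C=C(CBr)CBr | starting material
11 | isopropylmagnesium bromide | CC(C)[Mg]Br | starting material
12 | 2‑(bromomethyl)‑4‑methylpent‑1‑ene | C=C(CBr)CC(C)C | intermediate
13 | lithium enolate | [Li+].CC1=C([O-])CC[C@@](C)(O[Si](CC)(CC)CC)[C@@H]1C=C | intermediate
14 | trans‑dialkylated cyclohexanone | C[C@]1(CC(=C)CC(C)C)C(=O)CC[C@@](C)(O[Si](CC)(CC)CC)[C@@H]1C=C | intermediate
15 | keto aldehyde | C[C@]1(CC(=O)CC(C)C)C(=O)CC[C@@](C)(O[Si](CC)(CC)CC)[C@@H]1C=O | intermediate
16 | 4α‑OTES‑5αH‑eudesm‑6‑ene‑1,8‑dione | C[C@@]12CC(=O)C(C(C)C)=C[C@H]1[C@](C)(O[Si](CC)(CC)CC)CCC2=O | intermediate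
17 | 4α‑OTES‑5αH‑eudesm‑6‑ene‑1β,8β‑diol | C[C@@]12C[C@@H](O)C(C(C)C)=C[C@H]1[C@](C)(O[Si](CC)(CC)CC)CC[C@H]2O | intermediate
18 | 1β,8β‑bis‑mesylate | C[C@@]12C[C@@H](OS(C)(=O)=O)C(C(C)C)=C[C@H]1[C@](C)(O[Si](CC)(CC)CC)CC[C@H]2OS(C)(=O)=O | intermediate
19 | 4α‑OTES‑5αH‑eudesma‑6,8‑dien‑1β‑yl mesylate | C[C@@]12C=CC(C(C)C)=C[C@H]1[C@](C)(O[Si](CC)(CC)CC)CC[C@H]2OS(C)(=O)=O | intermediate
20 | 6α,8α‑diboryl‑7β‑isopropyl trans‑decalin 1β‑mesylate | C[C@@]12C[C@H](B)[C@@H](C(C)C)[C@H](B)[C@H]1[C@](C)(O[Si](CC)(CC)CC)CC[C@H]2OS(C)(=O)=O | intermediate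
21 | 4‑OTES‑germacra‑1(10),5‑dien‑8‑ylboronic acid | C/C1=C\CC[C@@](C)(O[Si](CC)(CC)CC)/C=C/[C@H](C(C)C)[C@@H](B(O)O)C1 | intermediate
22 | 4‑OTES‑germacra‑1(10),5‑dien‑8‑ol | C/C1=C\CC[C@@](C)(O[Si](CC)(CC)CC)/C=C/[C@H](C(C)C)[C@@H](O)C1 | intermediate
23 | 4‑(tert‑butyldimethylsilyloxy)benzoic acid | CC(C)(C)[Si](C)(C)Oc1ccc(cc1)C(=O)O | starting material
24 | bis‑silyl ester | C/C1=C\CC[C@@](C)(O[Si](CC)(CC)CC)/C=C/[C@H](C(C)C)[C@@H](OC(=O)c2ccc(O[Si](C)(C)C(C)(C)C)cc2)C1 | intermediate
25 | target | C/C1=C\CC[C@@](C)(O)/C=C/[C@H](C(C)C)[C@@H](OC(=O)c2ccc(O)cc2)C1 | target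

**Total step count:** 15. **Longest linear sequence:** 14 (steps 1–6 and 8–15).

**Steps most likely to fail**

*Step 13 (Proposed new method).* Several things may go wrong:
- incomplete second hydroboration of the crowded C6=C7 bond;
- boron delivery to C9;
- loss of the allylic borane stage by protonolysis;
- oxidation overtaking fragmentation.

The fallback uses only known chemistry. It sets out from diol 17 and returns at 22. Mitsunobu inversion (4‑nitrobenzoic acid, PPh3, DIAD) of the allylic 8β‑alcohol, the neopentyl 1β‑alcohol being inert, gives the 8α‑(4‑nitrobenzoate) F1. Mesylation of the remaining 1β‑alcohol gives the ester mesylate F2. Methanolysis (K2CO3, MeOH) gives the 8α‑allylic alcohol mesylate F3. BH3·THF then hydroborates the single C6=C7 alkene from the α face to the 6α‑borane F4. Aqueous NaOH triggers the established single‑boron boronate fragmentation directly to 22, so no peroxide is needed.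

*Step 6.* The β‑carbon is flanked by quaternary C4 and the α‑methyl group. The 1,4‑addition may therefore be sluggish, giving way to 1,2‑addition or enone reduction, and facial selectivity may erode.

The fallback moves the methyl group to a later point. It sets out from aldehyde 3 and returns at 9. Addition of 8 gives the dienol F5, RCM gives the cyclohexenol F6, and MnO2 gives the α‑unsubstituted enone F7. Copper‑mediated vinyl addition to this less hindered enone, trapped with MeI/HMPA, gives the 2‑methyl‑3‑vinyl ketone F8, whose C2 configuration is irrelevant. Thermodynamic silylation (TMSI, (Me3Si)2NH) then gives the more substituted silyl enol ether 9.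

*Step 10.* Enolisation of the aldehyde may epimerise C5. The silyloxy group may be lost by β‑elimination. A five‑ring aldol onto the C1 ketone may compete.

The fallback closes ring B by metathesis and never passes through an aldehyde. It sets out from 9 (through 13) and returns at 16. Alkylation of 13 with 2,3‑dibromopropene gives the vinyl bromide F9. Negishi coupling with (3‑methylbut‑1‑en‑2‑yl)zinc bromide and Pd(dppf)Cl2 gives the triene F10. RCM of the vinyl group with the isopropyl‑substituted methylidene gives the bicyclic methylidene diene F11, the trans arrangement of the two arms disfavouring the five‑membered alternative. Lemieux–Johnson cleavage (OsO4 cat., NaIO4) of the exposed exocyclic methylidene then gives 16.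

**Further compounds**
F1 | step 13 | 8α‑(4‑nitrobenzoyloxy)‑4α‑OTES‑5αH‑eudesm‑6‑en‑1β‑ol | C[C@@]12C[C@H](OC(=O)c3ccc(cc3)[N+](=O)[O-])C(C(C)C)=C[C@H]1[C@](C)(O[Si](CC)(CC)CC)CC[C@H]2O
F2 | step 13 | 1β‑mesylate of F1 | C[C@@]12C[C@H](OC(=O)c3ccc(cc3)[N+](=O)[O-])C(C(C)C)=C[C@H]1[C@](C)(O[Si](CC)(CC)CC)CC[C@H]2OS(C)(=O)=O
F3 | step 13 | 8α‑hydroxy‑4α‑OTES‑5αH‑eudesm‑6‑en‑1β‑yl mesylate | C[C@@]12C[C@H](O)C(C(C)C)=C[C@H]1[C@](C)(O[Si](CC)(CC)CC)CC[C@H]2OS(C)(=O)=O
F4 | step 13 | 6α‑boryl‑8α‑hydroxy‑7β‑isopropyl trans‑decalin 1β‑mesylate | C[C@@]12C[C@H](O)[C@@H](C(C)C)[C@H](B)[C@H]1[C@](C)(O[Si](CC)(CC)CC)CC[C@H]2OS(C)(=O)=O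
F5 | step 6 | (6R)‑6‑methyl‑6‑(triethylsilyloxy)octa‑1,7‑dien‑3‑ol | C=CC(O)CC[C@@](C)(O[Si](CC)(CC)CC)C=C
F6 | step 6 | (4R)‑4‑methyl‑4‑(triethylsilyloxy)cyclohex‑2‑en‑1‑ol | OC1CC[C@@](C)(O[Si](CC)(CC)CC)C=C1
F7 | step 6 | (4R)‑4‑methyl‑4‑(triethylsilyloxy)cyclohex‑2‑en‑1‑one | O=C1CC[C@@](C)(O[Si](CC)(CC)CC)C=C1
F8 | step 6 | (3R,4R)‑3‑ethenyl‑2,4‑dimethyl‑4‑(triethylsilyloxy)cyclohexan‑1‑one | CC1C(=O)CC[C@@](C)(O[Si](CC)(CC)CC)[C@@H]1C=C
F9 | step 10 | (2R,3R,4R)‑2‑(2‑bromoprop‑2‑enyl)‑3‑ethenyl‑2,4‑dimethyl‑4‑(triethylsilyloxy)cyclohexan‑1‑one | C[C@]1(CC(Br)=C)C(=O)CC[C@@](C)(O[Si](CC)(CC)CC)[C@@H]1C=C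
F10 | step 10 | (2R,3R,4R)‑3‑ethenyl‑2,4‑dimethyl‑2‑(4‑methyl‑2,3‑dimethylidenepentyl)‑4‑(triethylsilyloxy)cyclohexan‑1‑one | C[C@]1(CC(=C)C(=C)C(C)C)C(=O)CC[C@@](C)(O[Si](CC)(CC)CC)[C@@H]1C=C
F11 | step 10 | 8‑methylidene‑4α‑OTES‑5αH‑eudesm‑6‑en‑1‑one | C[C@@]12CC(=C)C(C(C)C)=C[C@H]1[C@](C)(O[Si](CC)(CC)CC)CCC2=O
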